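The route rests on the seven-membered ring segment C6(O-ester)–C7H2–C8(CH3)–C9 (epoxide at C8/C9, derived from a C8=C9 alkene). A β,γ-unsaturated carbinol of this kind is the retron of a one-carbon homologation of a 2-methylcyclohex-2-enone in which the alkenyl carbon migrates. The key step inserts C7 between C6 and C8 of a trans-fused hydrindenone that already holds C1, C4 and C5, turning its six-membered ring into the cyclohept-3-enone in one operation. The precursor comes from a cyclopentenone: one copper-catalysed asymmetric conjugate addition sets the quaternary ring-fusion carbon C1, and C4, C5, C6, C8 and C9 are relayed from its angular methyl group.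

Key step: step 7

Remark: locants C1–C10 in the text refer to the product skeleton (C1 methyl-bearing ring-fusion carbon, C2, C3, C4 isopropyl carbinol, C5 ring-fusion CH; C6 esterified carbinol, C7 CH2, C8 methyl-bearing epoxide carbon, C9, C10 CH2); the names in the compound list use ring-based numbering.

Step 1
Reactants: 1 3-ethoxycyclopent-2-en-1-one
Product: 3 3-(prop-2-en-1-yl)cyclopent-2-en-1-one, via allyl carbinol 2 (not isolated)
Conditions: allylMgBr, THF, 0 °C; then 1 M HCl, 0 °C to rt
Reagents that add atoms: allylmagnesium bromide, C=CC[Mg]Br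
Why: 1,2-addition of the Grignard reagent to the vinylogous ester followed by acid-induced loss of ethanol from the tertiary carbinol transposes the carbonyl (Stork–Danheiser sequence), and no stereocentre is formed.

Step 2
Reactants: 3 3-(prop-2-en-1-yl)cyclopent-2-en-1-one; 4 2-methylprop-2-enal (methacrolein)
Product: 6 (3R)-2-(1-hydroxy-2-methylprop-2-en-1-yl)-3-methyl-3-(prop-2-en-1-yl)cyclopentan-1-one, via aluminium enolate 5 (not isolated)
Conditions: Me3Al, Cu(O2CC4H3S) (copper thiophene-2-carboxylate, cat.), chiral N,N-bis(1-phenylethyl)-P,P-diphenylphosphinous amide ligand (cat., antipode giving the R centre), Et2O, −30 °C; then MeLi, THF, −78 °C; then 4, −78 °C; aq. NH4Cl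
Reagents that add atoms: trimethylaluminium, C[Al](C)C
Why: copper-catalysed asymmetric conjugate addition of methyl to the β,β-disubstituted enone sets quaternary C1 under ligand control, and the regiodefined enolate, activated as its lithium aluminate, undergoes aldol addition to methacrolein at C5; the configurations at C5 and at the carbinol carbon C6 are immaterial because both are erased in step 4.

Step 3
Reactants: 6 (3R)-2-(1-hydroxy-2-methylprop-2-en-1-yl)-3-methyl-3-(prop-2-en-1-yl)cyclopentan-1-one
Product: 7 (3aR)-7-hydroxy-3a,6-dimethyl-2,3,3a,4,7,7a-hexahydro-1H-inden-1-one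
Conditions: second-generation Grubbs catalyst (cat.), CH2Cl2, 40 °C
Reagents that add atoms: none
Why: ring-closing metathesis between the allyl group and the 1,1-disubstituted alkene closes the six-membered ring with its trisubstituted C8=C9 double bond and releases ethene, the free alcohol and the ketone being tolerated.

Step 4
Reactants: 7 (3aR)-7-hydroxy-3a,6-dimethyl-2,3,3a,4,7,7a-hexahydro-1H-inden-1-one
Product: 8 (3aR)-3a,6-dimethyl-3,3a,4,7a-tetrahydro-1H-indene-1,7(2H)-dione
Conditions: Dess–Martin periodinane, NaHCO3, CH2Cl2, 0 °C to rt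
Reagents that add atoms: none
Why: Dess–Martin oxidation of the allylic carbinol gives the enolised β-diketone, in which C5 is trigonal, so that all diastereomers of 7 converge to one compound whose only stereocentre is C1.

Step 5
Reactants: 8 (3aR)-3a,6-dimethyl-3,3a,4,7a-tetrahydro-1H-indene-1,7(2H)-dione
Product: 9 (3aR)-7-[(tert-butyldimethylsilyl)oxy]-3a,6-dimethyl-2,3,3a,4-tetrahydro-1H-inden-1-one
Conditions: TBSOTf (1.05 equiv), Et3N, CH2Cl2, −78 to 0 °C
Reagents that add atoms: tert-butyldimethylsilyl trifluoromethanesulfonate, CC(C)(C)[Si](C)(C)OS(=O)(=O)C(F)(F)F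
Why: O-silylation of the β-diketone enol should give, after equilibration of the silyl group between the two oxygens, the linearly conjugated silyloxy dienone in which the C6 carbonyl is masked and only the cyclopentanone carbonyl C4 stays electrophilic.

Step 6
Reactants: 9 (3aR)-7-[(tert-butyldimethylsilyl)oxy]-3a,6-dimethyl-2,3,3a,4-tetrahydro-1H-inden-1-one
Product: 11 (3R,3aR,7aR)-3-hydroxy-5,7a-dimethyl-3-(propan-2-yl)-1,2,3,3a,7,7a-hexahydro-4H-inden-4-one, via tertiary carbinol 10 (not isolated)
Conditions: iPrMgCl, CeCl3, THF, −78 °C; then TBAF, AcOH, THF, −78 to 0 °C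
Reagents that add atoms: isopropylmagnesium chloride, CC(C)[Mg]Cl
Why: the organocerium reagent adds 1,2 to the C4 carbonyl of the nearly planar bicyclic dienone from the face opposite the angular methyl group, which sets C4 with its hydroxyl cis to that methyl, and buffered fluoride then cleaves the silyl enol ether with protonation of C5 anti to the angular methyl to give the trans-fused, hydrogen-bonded β-hydroxy ketone.

Step 7
Reactants: 11 (3R,3aR,7aR)-3-hydroxy-5,7a-dimethyl-3-(propan-2-yl)-1,2,3,3a,7,7a-hexahydro-4H-inden-4-one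
Product: 13 (3R,3aR,8aR)-3-hydroxy-6,8a-dimethyl-3-(propan-2-yl)-2,3,3a,5,8,8a-hexahydroazulen-4(1H)-one, via silyl ketone 12 (not isolated)
Conditions: Me3Al (2.2 equiv), TMSCHN2, CH2Cl2, −78 to −20 °C; then TBAF, AcOH, THF, −78 to 0 °C
Reagents that add atoms: trimethylsilyldiazomethane, C[Si](C)(C)C=[N+]=[N-]
Why: Me3Al first turns the C4 hydroxyl into an aluminium alkoxide that chelates and activates the C6 carbonyl; the diazo carbon adds to C6, and in the β-diazonium alkoxide the alkenyl carbon C8 shifts to the new carbon with loss of N2, so that C7 is inserted between C6 and C8 and the six-membered ring becomes the seven-membered one. The closest known reaction type is the Lewis-acid-promoted diazoalkane homologation (Tiffeneau–Demjanov-type ring expansion) of conjugated cyclohexenones, which proceeds with alkenyl migration to β,γ-unsaturated cycloheptenones. No ring is closed: an existing carbocycle is enlarged by one atom through a 1,2-shift, and buffered fluoride then removes the C7 silyl group by α-protonation of the dienolate, which keeps the double bond at C8=C9. No stereocentre is created, and C1, C4 and C5 are untouched because enolisation is directed towards C7. The step needs migration of C8 and not of C5: C5 is a congested methine between two fully substituted carbons, carries the electron-withdrawing β-oxygen and is tied into the six-membered aluminium chelate, whereas the sp2 carbon is a good migrating group. It also needs carbonyl addition to win over dipolar cycloaddition, which the low temperature, the Lewis-acid activation and the trisubstituted α-methylated double bond should favour.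

Step 8
Reactants: 13 (3R,3aR,8aR)-3-hydroxy-6,8a-dimethyl-3-(propan-2-yl)-2,3,3a,5,8,8a-hexahydroazulen-4(1H)-one
Product: 14 (3R,3aS,4S,8aR)-6,8a-dimethyl-3-(propan-2-yl)-1,2,3,3a,4,5,8,8a-octahydroazulene-3,4-diol
Conditions: Me4NBH(OAc)3, AcOH, MeCN, −30 °C
Reagents that add atoms: none
Why: the tertiary C4 hydroxyl binds the acetoxyborohydride and delivers hydride intramolecularly to the β face of the C6 ketone (Evans–Saksena directed reduction), which gives the 1,3-anti diol with the C6 hydroxyl α, and only the trans-fused C5 epimer, whose C4–O and C6=O are syn, can react in this way.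

Step 9
Reactants: 14 (3R,3aS,4S,8aR)-6,8a-dimethyl-3-(propan-2-yl)-1,2,3,3a,4,5,8,8a-octahydroazulene-3,4-diol
Product: 15 (3R,3aS,4S,6R,7S,8aR)-6,7-epoxy-6,8a-dimethyl-3-(propan-2-yl)decahydroazulene-3,4-diol
Conditions: VO(acac)2 (cat.), t-BuOOH, CH2Cl2, 0 °C
Reagents that add atoms: tert-butyl hydroperoxide, CC(C)(C)OO
Why: vanadium-catalysed epoxidation directed by the homoallylic C6 hydroxyl delivers oxygen to the C8=C9 double bond on the face of that hydroxyl (α), setting C8 and C9, while the remote tertiary hydroxyl on the opposite face cannot compete.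

Step 10
Reactants: 15 (3R,3aS,4S,6R,7S,8aR)-6,7-epoxy-6,8a-dimethyl-3-(propan-2-yl)decahydroazulene-3,4-diol; 16 3,4-dimethoxybenzoyl chloride
Product: 17 (3R,3aS,4S,6R,7S,8aR)-6,7-epoxy-3-hydroxy-6,8a-dimethyl-3-(propan-2-yl)decahydroazulen-4-yl 3,4-dimethoxybenzoate
Conditions: Et3N, DMAP (cat.), CH2Cl2, 0 °C to rt
Reagents that add atoms: none
Why: DMAP-catalysed acylation esterifies the secondary C6 alcohol, while the hindered tertiary C4 alcohol and the epoxide should be inert under these mildly basic conditions.

Compound list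

1 | 3-ethoxycyclopent-2-en-1-one | CCOC1=CC(=O)CC1 | starting material
2 | 1-allyl-3-ethoxycyclopent-2-en-1-ol (racemic, as its magnesium alkoxide in the flask) | CCOC1=CC(O)(CC=C)CC1 | intermediate (not isolated)
3 | 3-(prop-2-en-1-yl)cyclopent-2-en-1-one | C=CCC1=CC(=O)CC1 | intermediate
4 | 2-methylprop-2-enal (methacrolein) | CC(=C)C=O | starting material
5 | dimethylaluminium (R)-3-methyl-3-(prop-2-en-1-yl)cyclopent-1-en-1-olate | C=CC[C@@]1(C)CCC(O[Al](C)C)=C1 | intermediate (not isolated)
6 | (3R)-2-(1-hydroxy-2-methylprop-2-en-1-yl)-3-methyl-3-(prop-2-en-1-yl)cyclopentan-1-one, mixture of epimers at C2 and at the carbinol carbon | C=CC[C@@]1(C)CCC(=O)C1C(O)C(C)=C | intermediate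
7 | (3aR)-7-hydroxy-3a,6-dimethyl-2,3,3a,4,7,7a-hexahydro-1H-inden-1-one, mixture of epimers at C7 and C7a | OC2C(C)=CC[C@@]3(C)CCC(=O)C23 | intermediate
8 | (3aR)-3a,6-dimethyl-3,3a,4,7a-tetrahydro-1H-indene-1,7(2H)-dione (enolised β-diketone, C7a epimerisable) | O=C2C(C)=CC[C@@]3(C)CCC(=O)C23 | intermediate
9 | (3aR)-7-[(tert-butyldimethylsilyl)oxy]-3a,6-dimethyl-2,3,3a,4-tetrahydro-1H-inden-1-one | CC(C)(C)[Si](C)(C)OC2=C3C(=O)CC[C@]3(C)CC=C2C | intermediate
10 | (1R,3aR)-7-[(tert-butyldimethylsilyl)oxy]-3a,6-dimethyl-1-(propan-2-yl)-2,3,3a,4-tetrahydro-1H-inden-1-ol | CC(C)(C)[Si](C)(C)OC2=C3[C@](O)(C(C)C)CC[C@]3(C)CC=C2C | intermediate (not isolated)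
11 | (3R,3aR,7aR)-3-hydroxy-5,7a-dimethyl-3-(propan-2-yl)-1,2,3,3a,7,7a-hexahydro-4H-inden-4-one | O=C2C(C)=CC[C@@]3(C)CC[C@@](O)(C(C)C)[C@H]23 | intermediate
12 | C7-trimethylsilyl derivative of 13 (silyl on the CH between the carbonyl and the alkene, both epimers) | O=C2C([Si](C)(C)C)C(C)=CC[C@@]3(C)CC[C@@](O)(C(C)C)[C@H]23 | intermediate (not isolated)
13 | (3R,3aR,8aR)-3-hydroxy-6,8a-dimethyl-3-(propan-2-yl)-2,3,3a,5,8,8a-hexahydroazulen-4(1H)-one | O=C2CC(C)=CC[C@@]3(C)CC[C@@](O)(C(C)C)[C@H]23 | intermediate
14 | (3R,3aS,4S,8aR)-6,8a-dimethyl-3-(propan-2-yl)-1,2,3,3a,4,5,8,8a-octahydroazulene-3,4-diol | O[C@H]2CC(C)=CC[C@@]3(C)CC[C@@](O)(C(C)C)[C@H]23 | intermediate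
15 | (3R,3aS,4S,6R,7S,8aR)-6,7-epoxy-6,8a-dimethyl-3-(propan-2-yl)decahydroazulene-3,4-diol | O[C@H]2C[C@@]3(C)O[C@H]3C[C@@]3(C)CC[C@@](O)(C(C)C)[C@H]23 | intermediate
16 | 3,4-dimethoxybenzoyl chloride | COc1ccc(C(Cl)=O)cc1OC | starting material
17 | (3R,3aS,4S,6R,7S,8aR)-6,7-epoxy-3-hydroxy-6,8a-dimethyl-3-(propan-2-yl)decahydroazulen-4-yl 3,4-dimethoxybenzoate | COc1ccc(C(=O)O[C@H]2C[C@@]3(C)O[C@H]3C[C@@]3(C)CC[C@@](O)(C(C)C)[C@H]23)cc1OC | target

Total step count: 10. Longest linear sequence: 10 steps (from 1 to 17).

Steps most likely to fail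

1. Step 7. What may go wrong: the saturated carbon C5 migrates instead of the alkenyl carbon C8, the diazoalkane adds across the enone double bond, or the double bond slips into conjugation while the silyl group is removed. Fallback (from 11, back at 13): ring expansion by cyclopropanation and fragmentation, in which the position of the new carbon is fixed by connectivity. Soft enolisation of 11 with TMSOTf and Et3N (CH2Cl2, 0 °C) should silylate the C4 hydroxyl and give the extended bis(trimethylsilyl) dienol ether F1. Simmons–Smith cyclopropanation of its electron-rich C6=C8 enol ether bond (Et2Zn, CH2I2) gives the siloxy vinylcyclopropane F2, whose new CH2 already bridges C6 and C8. TBAF buffered with AcOH then frees the cyclopropanolate; the internal C6–C8 bond breaks to the ketone and an allyl anion stabilised by C9=C10, and protonation at C10 should give 13.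

2. Step 6. What may go wrong: ionisation of the tertiary, doubly allylic alkoxide with loss of the C4 oxygen, attack of the reagent on the methyl-bearing face, or protonation of C5 to the cis-fused ketone. Fallback (from 6, back at 11): C4 is set in the monocyclic series instead. The diastereomers of 6 with the C5 side chain cis to the C1 methyl group are separated by chromatography and treated with iPrMgCl and CeCl3 (THF, −78 °C); addition anti to the adjacent C5 substituent should give the diene diol F3. Ring-closing metathesis with the second-generation Grubbs catalyst gives the bicyclic allylic alcohol F4, and MnO2 (CH2Cl2) oxidises its allylic carbinol to 11.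

3. Step 2. What may go wrong: the aluminium enolate adds sluggishly or reversibly to the enal, or the enal polymerises under the basic conditions. Fallback (from 3, back at 6): the same conjugate addition is quenched with TMSCl and Et3N and the trimethylsilyl enol ether F5 is isolated; a Mukaiyama aldol addition of F5 to 4 with BF3·OEt2 in CH2Cl2 at −78 °C should then give 6.

Further compounds

F1 | step 7 | extended bis(trimethylsilyl) dienol ether of 11 (C4–OSiMe3; Me3SiO–C6=C8 and C9=C10) | C[Si](C)(C)OC2=C(C)C=C[C@@]3(C)CC[C@@](O[Si](C)(C)C)(C(C)C)[C@H]23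
F2 | step 7 | siloxy vinylcyclopropane from F1 (CH2 bridging C6 and C8, C9=C10 retained) | C[Si](C)(C)OC24CC4(C)C=C[C@@]3(C)CC[C@@](O[Si](C)(C)C)(C(C)C)[C@H]23
F3 | step 6 | (1R,2S,3R)-2-(1-hydroxy-2-methylprop-2-en-1-yl)-3-methyl-1-(propan-2-yl)-3-(prop-2-en-1-yl)cyclopentan-1-ol (carbinol epimers) | C=CC[C@@]1(C)CC[C@@](O)(C(C)C)[C@@H]1C(O)C(C)=C
F4 | step 6 | (3R,3aS,7aR)-5,7a-dimethyl-3-(propan-2-yl)-2,3,3a,4,7,7a-hexahydro-1H-indene-3,4-diol (epimers at C4) | OC2C(C)=CC[C@@]3(C)CC[C@@](O)(C(C)C)[C@H]23
F5 | step 2 | (R)-trimethyl{[3-methyl-3-(prop-2-en-1-yl)cyclopent-1-en-1-yl]oxy}silane | C=CC[C@@]1(C)CCC(O[Si](C)(C)C)=C1
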